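The readings are simulated for substances that don't exist, and the scatter is random.

The partner was the charge I read first. The scheme passes one partner through the catalyst for each substrate that reacts, and the amber flask holds 0.600 equiv, less than the substrate, so partner is the limiting reagent. The amber flask therefore has a ceiling of 60.0 %, the part of the substrate its partner charge can turn over.

| setting | amber | grey | flask |
|---|---|---|---|
| substrate | 0.87 M | 0.87 M | 0.87 M |
| partner | 0.60 equiv | 0.60 equiv | 0.600 equiv |
| scavenger | 1.2 equiv | 1.8 equiv | 1.20 equiv |
| free catalyst | 11 mol% | 11 mol% | 11 mol% |
| remark | the very flask that is asked about, followed so far | run made earlier |  |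
| time |  |  | 25 min |

| run | time / min | substrate / % | product / % |
|---|---|---|---|
| amber | 2.50 | 96.1 | 3.4 |
| amber | 5.00 | 85.7 | 11.2 |
| amber | 8.00 | 81.1 | 21.1 |
| amber | 10.0 | 76.7 | 24.7 |
| grey | 2.00 | 97.6 | 3.2 |
| grey | 5.00 | 86.9 | 13.2 |
| grey | 10.0 | 75.4 | 22.6 |
| grey | 25.0 | 60.5 | 40.2 |

(standard deviation of a reading: 1 percentage point)

- released group is meant together with its idle adduct
- the analysis behind the earlier runs scatters by 1 percentage point, standard deviation
- reactions considered so far: catalyst intermediate B -> catalyst intermediate C; scavenger + released group -> scavenged by-product; partner + free catalyst -> catalyst intermediate A; substrate + catalyst intermediate C -> catalyst intermediate D; catalyst intermediate A -> released group + catalyst intermediate B; catalyst intermediate D -> free catalyst + product; partner + released group <-> idle adduct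
- the earlier runs do not show how much of partner is bound; that part of a forecast is a guess

- part of the substrate that has reacted at 25 min
- share of the unused partner that is free and not bound as idle adduct, at 25 min

At 10.0 min the amber run read 24.7 % of product and the grey run 22.6 %, though grey held 1.8 equiv of scavenger against amber's 1.2 equiv. So I took grey as a guide: at 25.0 min it read 40.2 %, which left 20 percentage points of headroom under the same ceiling, and I committed to amber near that reading. But these runs do not show how the unused partner divides.

The forecast gave 39 % reacted and 68 % of the unused partner free, saying "The free share is largely a guess".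

The flask gave 37.7 % and 24.1 %.

    catalyst intermediate B → catalyst intermediate C (k = 0.0280 s⁻¹)
    scavenger + released group → scavenged by-product (k = 0.00890 M⁻¹ s⁻¹)
    partner + free catalyst → catalyst intermediate A (k = 0.0260 M⁻¹ s⁻¹)
    substrate + catalyst intermediate C → catalyst intermediate D (k = 0.0300 M⁻¹ s⁻¹)
    catalyst intermediate A → released group + catalyst intermediate B (k = 0.0320 s⁻¹)
    catalyst intermediate D → free catalyst + product (k = 0.810 s⁻¹)
    partner + released group ⇌ idle adduct, settled at all times (K = 140 M⁻¹)

In this flask the headroom at 25 min was 22 points, or 0.194 M: idle adduct stood at 0.137 M, free partner at 0.0437 M, and the remainder in catalyst intermediates A, B and C. After 250 min this flask reached 60.0 %, level with its ceiling. The neighbour flask with 0.240 equiv of partner has a ceiling of 24.0 % and at 25.0 min had reached 18.1 %, a headroom of 0.0517 M, with idle adduct at 0.0272 M and a free share of 41.3 %.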